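**Retrosynthetic overview**

1. The target is reached from its hexabenzyl ether by neutral hydrogenolysis, because the all-cis C1 centre α to the ketone is base-labile.
2. The hexabenzyl ether comes from an acyclic keto aryl triflate: Pd-catalysed intramolecular enolate arylation closes the five-membered ring (ring B) between C1 and C7a of the oxygenated benzo ring (ring A), and a cold quench of the product enolate sets C1.
3. Enabling feature: C1 is α to the aryl ketone, and C7a is meta to both ring A oxygens (C4, C6), i.e. the third oxygen site of a phloroglucinol. Ring A is therefore brought in as a phloroglucinol whose third oxygen first anchors a temporary lactone and then leaves as triflate.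
4. The keto triflate comes from a cis-4,5-diaryl benzo-ε-lactone (temporary seven-membered ring), opened with an aryl Grignard reagent so that its acyl carbon becomes the aroyl carbon. The lactone comes from a carbene-catalysed [4+3] annulation of an ortho-quinone methide with a cinnamaldehyde, which sets C2 and C3.
5. Ring order: temporary seven-membered lactone (formed, then opened) first, five-membered carbocycle last.

Key step: step 8

Remark on the chemistry: the SMILES places the aroyl group (C1) and both aryl groups (C2, C3) on one face of the indane (1R,2R,3R), so the route is planned for this all-cis isomer; the enantiomer of the triazolium precatalyst in step 5 is taken to be the one that delivers the (4S,5R) lactone (both antipodes are commercial).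

Step 1
Reactants: 1 2,4,6-trihydroxybenzaldehyde
Product: 2 2,4-bis(benzyloxy)-6-hydroxybenzaldehyde
Conditions: BnBr (2.05 equiv), K2CO3, DMF, rt
Reagents that add atoms: benzyl bromide, BrCc1ccccc1
Why: Williamson etherification in which the 4-hydroxyl and one of the two equivalent 2-hydroxyls are alkylated while the last ortho-hydroxyl, hydrogen-bonded to the formyl oxygen, should stay free; no stereocentre is formed.

Step 2
Reactants: 2 2,4-bis(benzyloxy)-6-hydroxybenzaldehyde; 3 1,3-bis(benzyloxy)-5-bromobenzene
Product: 5 3,5-bis(benzyloxy)-2-{[3,5-bis(benzyloxy)phenyl](hydroxy)methyl}phenol (racemic), via aryl Grignard reagent 4 (not isolated)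
Conditions: 3 (2.3 equiv), Mg, THF, 50 °C; then 2, THF, 0 °C → rt; aq. NH4Cl
Reagents that add atoms: none
Why: Grignard addition to the aldehyde, the first equivalent of 4 deprotonating the phenol and the second adding to the chelated formyl group; the carbinol centre is formed racemic and is erased in step 5.

Step 3
Reactants: 5 3,5-bis(benzyloxy)-2-{[3,5-bis(benzyloxy)phenyl](hydroxy)methyl}phenol
Product: 6 3,5-bis(benzyloxy)-2-{[3,5-bis(benzyloxy)phenyl](4-methylbenzenesulfonyl)methyl}phenol (racemic)
Conditions: TolSO2Na (1.5 equiv), HCO2H–H2O, CH2Cl2, rt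
Reagents that add atoms: sodium 4-methylbenzenesulfinate, [Na+].[O-]S(=O)c1ccc(C)cc1
Why: SN1-type substitution in which the electron-rich ortho-hydroxybenzhydrol ionises to the ortho-quinone methide/benzhydryl cation and is captured at sulfur by the sulfinate, giving a storable sulfone that releases the quinone methide under mild base; the centre stays racemic.

Step 4
Reactants: 7 4-(benzyloxy)benzaldehyde
Product: 8 (2E)-3-[4-(benzyloxy)phenyl]prop-2-enal
Conditions: Ph3P=CHCHO (1.05 equiv), toluene, 80 °C
Reagents that add atoms: (triphenylphosphoranylidene)acetaldehyde, O=CC=P(c1ccccc1)(c1ccccc1)c1ccccc1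
Why: Wittig olefination with a formyl-stabilised ylide, which should give the E-enal.

Step 5
Reactants: 6 3,5-bis(benzyloxy)-2-{[3,5-bis(benzyloxy)phenyl](4-methylbenzenesulfonyl)methyl}phenol; 8 (2E)-3-[4-(benzyloxy)phenyl]prop-2-enal
Product: 10 (4S,5R)-6,8-bis(benzyloxy)-4-[4-(benzyloxy)phenyl]-5-[3,5-bis(benzyloxy)phenyl]-4,5-dihydro-1-benzoxepin-2(3H)-one, via ortho-quinone methide 9 (not isolated)
Conditions: chiral aminoindanol-derived N-mesityl triazolium chloride (15 mol %), Cs2CO3 (2.2 equiv), 4 Å MS, THF, 0 °C → rt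
Reagents that add atoms: none
Why: Carbonate eliminates sulfinate from 6 to give 9, the chiral triazolylidene turns 8 into a homoenolate whose β-carbon adds to the methide carbon, and the acyl azolium is closed by the phenoxide (carbene-catalysed [4+3] annulation, known to be cis-selective with aryl-substituted ortho-quinone methides); this C–C bond formation sets both stereocentres, cis to each other and in the absolute sense fixed by the shielded face of the catalyst-bound homoenolate.

Step 6
Reactants: 10 (4S,5R)-6,8-bis(benzyloxy)-4-[4-(benzyloxy)phenyl]-5-[3,5-bis(benzyloxy)phenyl]-4,5-dihydro-1-benzoxepin-2(3H)-one; 11 [4-(benzyloxy)phenyl]magnesium bromide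
Product: 13 (3S,4R)-4-[2,4-bis(benzyloxy)-6-hydroxyphenyl]-4-[3,5-bis(benzyloxy)phenyl]-1,3-bis[4-(benzyloxy)phenyl]butan-1-one, via N-methoxy-N-methylamide 12 (not isolated)
Conditions: MeNH(OMe)·HCl (1.5 equiv), iPrMgCl (3.1 equiv), THF, −20 → 0 °C; then 11 (2.5 equiv), 0 °C → rt; aq. NH4Cl
Reagents that add atoms: none
Why: Aminolysis of the aryl lactone by the magnesium amide of N,O-dimethylhydroxylamine followed by Weinreb ketone synthesis with 11, the chelated tetrahedral intermediate preventing over-addition; both stereocentres are remote from the reacting carbonyl and are untouched.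

Step 7
Reactants: 13 (3S,4R)-4-[2,4-bis(benzyloxy)-6-hydroxyphenyl]-4-[3,5-bis(benzyloxy)phenyl]-1,3-bis[4-(benzyloxy)phenyl]butan-1-one
Product: 14 3,5-bis(benzyloxy)-2-{(1R,2S)-1-[3,5-bis(benzyloxy)phenyl]-2,4-bis[4-(benzyloxy)phenyl]-4-oxobutyl}phenyl trifluoromethanesulfonate
Conditions: PhNTf2 (1.2 equiv), Et3N, DMAP (cat.), CH2Cl2, 0 °C → rt
Reagents that add atoms: N-phenylbis(trifluoromethanesulfonimide), O=S(=O)(N(c1ccccc1)S(=O)(=O)C(F)(F)F)C(F)(F)F
Why: O-Sulfonylation of the phenol with a mild triflyl donor; the ketone is not enolised by triethylamine at this temperature and the stereocentres are untouched.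

Step 8
Reactants: 14 3,5-bis(benzyloxy)-2-{(1R,2S)-1-[3,5-bis(benzyloxy)phenyl]-2,4-bis[4-(benzyloxy)phenyl]-4-oxobutyl}phenyl trifluoromethanesulfonate
Product: 16 [4-(benzyloxy)phenyl]{(1R,2R,3R)-4,6-bis(benzyloxy)-3-[3,5-bis(benzyloxy)phenyl]-2-[4-(benzyloxy)phenyl]-2,3-dihydro-1H-inden-1-yl}methanone, via sodium enolate 15 (not isolated)
Conditions: Pd2(dba)3 (2.5 mol %), XPhos (6 mol %), NaOtBu (2.5 equiv), toluene, 60 °C; then THF, −78 °C, AcOH (5 equiv); pH 7 buffer
Reagents that add atoms: none
Why: NaOtBu converts the only enolisable position (C1, the CH2 α to the aryl ketone) into the enolate, zerovalent palladium ligated by XPhos inserts into the C7a–OTf bond, the enolate displaces triflate on palladium to give a C-bound six-membered palladacycle, and reductive elimination forms the C1–C7a bond. The closest known reaction type is the palladium-catalysed intramolecular α-arylation of ketones with aryl halides and triflates, which is established for the closure of 1-acylindanes. The five-membered carbocycle (ring B) is closed in the 5-exo sense by attack of the enolate α-carbon on the arylpalladium carbon of ring A. C1 is the only new stereocentre: under the excess base the product is held as the planar exocyclic enolate 15, and C1 is fixed only in the quench at −78 °C, where the proton should enter from the face opposite the cis C2 and C3 aryl groups (kinetic protonation of an exocyclic enolate from its less hindered face), which places the aroyl group on the face of both aryl groups. The step needs C- over O-arylation, closure at C7a and not at an ortho carbon of the other aryl rings, and a non-equilibrating protonation; these are secured by the five- against seven-membered ring preference of enolate arylation, by the triflate that marks C7a (a carbon meta to both ether oxygens that no electrophilic cyclisation would choose), and by the cold acidic quench with neutral work-up.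

Step 9
Reactants: 16 [4-(benzyloxy)phenyl]{(1R,2R,3R)-4,6-bis(benzyloxy)-3-[3,5-bis(benzyloxy)phenyl]-2-[4-(benzyloxy)phenyl]-2,3-dihydro-1H-inden-1-yl}methanone
Product: 17 [(1R,2R,3R)-3-(3,5-dihydroxyphenyl)-4,6-dihydroxy-2-(4-hydroxyphenyl)-2,3-dihydro-1H-inden-1-yl](4-hydroxyphenyl)methanone
Conditions: H2 (1 atm), Pd/C, EtOAc–MeOH, rt
Reagents that add atoms: none
Why: Hydrogenolysis of the six aryl benzyl ethers over Pd/C in neutral medium, chosen so that the C1 centre α to the ketone cannot enolise; the electron-rich aryl ketone should be reduced much more slowly than the ethers are cleaved.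

**Compound list**

1 | 2,4,6-trihydroxybenzaldehyde | O=Cc1c(O)cc(O)cc1O | starting material
2 | 2,4-bis(benzyloxy)-6-hydroxybenzaldehyde | O=Cc1c(O)cc(OCc2ccccc2)cc1OCc1ccccc1 | intermediate
3 | 1,3-bis(benzyloxy)-5-bromobenzene | Brc1cc(OCc2ccccc2)cc(OCc2ccccc2)c1 | starting material
4 | [3,5-bis(benzyloxy)phenyl]magnesium bromide | Br[Mg]c1cc(OCc2ccccc2)cc(OCc2ccccc2)c1 | intermediate
5 | 3,5-bis(benzyloxy)-2-{[3,5-bis(benzyloxy)phenyl](hydroxy)methyl}phenol (racemic) | OC(c1cc(OCc2ccccc2)cc(OCc2ccccc2)c1)c1c(O)cc(OCc2ccccc2)cc1OCc1ccccc1 | intermediate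
6 | 3,5-bis(benzyloxy)-2-{[3,5-bis(benzyloxy)phenyl](4-methylbenzenesulfonyl)methyl}phenol (racemic) | Cc1ccc(cc1)S(=O)(=O)C(c1cc(OCc2ccccc2)cc(OCc2ccccc2)c1)c1c(O)cc(OCc2ccccc2)cc1OCc1ccccc1 | intermediate
7 | 4-(benzyloxy)benzaldehyde | O=Cc1ccc(OCc2ccccc2)cc1 | starting material
8 | (2E)-3-[4-(benzyloxy)phenyl]prop-2-enal | O=C/C=C/c1ccc(OCc2ccccc2)cc1 | intermediate
9 | 3,5-bis(benzyloxy)-6-{[3,5-bis(benzyloxy)phenyl]methylidene}cyclohexa-2,4-dien-1-one (ortho-quinone methide, alkene geometry not defined) | O=C1C=C(OCc2ccccc2)C=C(OCc2ccccc2)C1=Cc1cc(OCc2ccccc2)cc(OCc2ccccc2)c1 | intermediate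
10 | (4S,5R)-6,8-bis(benzyloxy)-4-[4-(benzyloxy)phenyl]-5-[3,5-bis(benzyloxy)phenyl]-4,5-dihydro-1-benzoxepin-2(3H)-one (cis) | O1c2cc(OCc3ccccc3)cc(OCc3ccccc3)c2[C@@H](c2cc(OCc3ccccc3)cc(OCc3ccccc3)c2)[C@H](CC1=O)c1ccc(OCc2ccccc2)cc1 | intermediate
11 | [4-(benzyloxy)phenyl]magnesium bromide | Br[Mg]c1ccc(OCc2ccccc2)cc1 | starting material
12 | (3S,4R)-4-[2,4-bis(benzyloxy)-6-hydroxyphenyl]-4-[3,5-bis(benzyloxy)phenyl]-3-[4-(benzyloxy)phenyl]-N-methoxy-N-methylbutanamide | Oc1cc(OCc2ccccc2)cc(OCc2ccccc2)c1[C@@H](c1cc(OCc2ccccc2)cc(OCc2ccccc2)c1)[C@H](CC(=O)N(C)OC)c1ccc(OCc2ccccc2)cc1 | intermediate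
13 | (3S,4R)-4-[2,4-bis(benzyloxy)-6-hydroxyphenyl]-4-[3,5-bis(benzyloxy)phenyl]-1,3-bis[4-(benzyloxy)phenyl]butan-1-one | Oc1cc(OCc2ccccc2)cc(OCc2ccccc2)c1[C@@H](c1cc(OCc2ccccc2)cc(OCc2ccccc2)c1)[C@H](CC(=O)c1ccc(OCc2ccccc2)cc1)c1ccc(OCc2ccccc2)cc1 | intermediate
14 | 3,5-bis(benzyloxy)-2-{(1R,2S)-1-[3,5-bis(benzyloxy)phenyl]-2,4-bis[4-(benzyloxy)phenyl]-4-oxobutyl}phenyl trifluoromethanesulfonate | FC(F)(F)S(=O)(=O)Oc1cc(OCc2ccccc2)cc(OCc2ccccc2)c1[C@@H](c1cc(OCc2ccccc2)cc(OCc2ccccc2)c1)[C@H](CC(=O)c1ccc(OCc2ccccc2)cc1)c1ccc(OCc2ccccc2)cc1 | intermediate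
15 | sodium [4-(benzyloxy)phenyl]{4,6-bis(benzyloxy)-3-[3,5-bis(benzyloxy)phenyl]-2-[4-(benzyloxy)phenyl]-2,3-dihydro-1H-inden-1-ylidene}methanolate (C2 and C3 configured as in 14; enolate geometry not defined) | [Na+].[O-]C(c1ccc(OCc2ccccc2)cc1)=C1c2cc(OCc3ccccc3)cc(OCc3ccccc3)c2[C@@H](c2cc(OCc3ccccc3)cc(OCc3ccccc3)c2)[C@H]1c1ccc(OCc2ccccc2)cc1 | intermediate
16 | [4-(benzyloxy)phenyl]{(1R,2R,3R)-4,6-bis(benzyloxy)-3-[3,5-bis(benzyloxy)phenyl]-2-[4-(benzyloxy)phenyl]-2,3-dihydro-1H-inden-1-yl}methanone | O=C(c1ccc(OCc2ccccc2)cc1)[C@H]1c2cc(OCc3ccccc3)cc(OCc3ccccc3)c2[C@@H](c2cc(OCc3ccccc3)cc(OCc3ccccc3)c2)[C@H]1c1ccc(OCc2ccccc2)cc1 | intermediate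
17 | [(1R,2R,3R)-3-(3,5-dihydroxyphenyl)-4,6-dihydroxy-2-(4-hydroxyphenyl)-2,3-dihydro-1H-inden-1-yl](4-hydroxyphenyl)methanone | O=C(c1ccc(O)cc1)[C@H]1c2cc(O)cc(O)c2[C@@H](c2cc(O)cc(O)c2)[C@H]1c1ccc(O)cc1 | target

**Step count and risks**

Total step count: 9. Longest linear sequence: 8 steps (steps 1, 2, 3, 5, 6, 7, 8, 9); step 4 is a one-step branch.

Steps most likely to fail:

Step 8 (key step). What may go wrong: the protonation of enolate 15 may not discriminate between its two faces, or the all-cis ketone may re-enolise during work-up and equilibrate at C1 toward the 1,2-trans arrangement. Fallback: the face selection is moved from a protonation to a hydrogenation. Setting out again from 14, the arylation is run as in step 8 but the enolate is intercepted at −78 °C with PhSeCl in place of acetic acid. This should give the α-selanyl ketone [4-(benzyloxy)phenyl]{(1S,2S,3R)-4,6-bis(benzyloxy)-3-[3,5-bis(benzyloxy)phenyl]-2-[4-(benzyloxy)phenyl]-1-(phenylselanyl)-2,3-dihydro-1H-inden-1-yl}methanone F1, selenium entering anti to the C2 aryl and hence syn to H-2. Oxidation with H2O2 in buffered CH2Cl2 at 0 °C and syn-elimination of the selenoxide should give the indene enone [4-(benzyloxy)phenyl]{(1S)-5,7-bis(benzyloxy)-1-[3,5-bis(benzyloxy)phenyl]-2-[4-(benzyloxy)phenyl]-1H-inden-3-yl}methanone F2, in which only the former C3 is stereogenic; it is kept away from base. Hydrogenation over Pd/C in EtOAc–MeOH should add hydrogen to the tetrasubstituted ring double bond from the face opposite the remaining aryl-bearing stereocentre, as is known for 1,2,3-trisubstituted indenes, and should remove the six benzyl groups in the same operation. The sequence comes back to the route at 17. Because F2 no longer carries the C2 stereocentre, this fallback also absorbs a loss of cis selectivity in step 5.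

Step 5. What may go wrong: the homoenolate may add to the hindered, electron-rich ortho-quinone methide with poor discrimination of the faces (erosion of enantiomeric purity), or it may be protonated at its β-carbon and diverted into the enolate [4+2] manifold. Fallback: asymmetric induction by the catalyst is given up and replaced by resolution. Setting out from 6 and 8, the annulation is run with the small achiral carbene generated from 1,3-dimesitylimidazolium chloride and Cs2CO3, a catalyst class that favours homoenolate reactivity. It should give the racemic cis lactone, that is 10 together with its enantiomer (4R,5S)-6,8-bis(benzyloxy)-4-[4-(benzyloxy)phenyl]-5-[3,5-bis(benzyloxy)phenyl]-4,5-dihydro-1-benzoxepin-2(3H)-one F3. The enantiomers are separated by preparative chromatography on a chiral stationary phase, and the (4S,5R) enantiomer re-enters the route at 10.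

Step 9. What may go wrong: over-reduction of the aryl ketone (to the carbinol or the methylene compound) while the last benzyl ethers are still being cleaved. Fallback: the reductive cleavage is replaced by a non-reductive Lewis-acid cleavage. Setting out from 16, BCl3 with pentamethylbenzene as benzyl-cation scavenger in CH2Cl2 at −78 °C, quenched cold with methanol, should give 17 directly, where the sequence rejoins the route; no further compound arises (F0).

Further compounds
F1 | step 8 | [4-(benzyloxy)phenyl]{(1S,2S,3R)-4,6-bis(benzyloxy)-3-[3,5-bis(benzyloxy)phenyl]-2-[4-(benzyloxy)phenyl]-1-(phenylselanyl)-2,3-dihydro-1H-inden-1-yl}methanone | O=C(c1ccc(OCc2ccccc2)cc1)[C@@]1([Se]c2ccccc2)c2cc(OCc3ccccc3)cc(OCc3ccccc3)c2[C@@H](c2cc(OCc3ccccc3)cc(OCc3ccccc3)c2)[C@H]1c1ccc(OCc2ccccc2)cc1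
F2 | step 8 | [4-(benzyloxy)phenyl]{(1S)-5,7-bis(benzyloxy)-1-[3,5-bis(benzyloxy)phenyl]-2-[4-(benzyloxy)phenyl]-1H-inden-3-yl}methanone | O=C(c1ccc(OCc2ccccc2)cc1)C=1c2cc(OCc3ccccc3)cc(OCc3ccccc3)c2[C@@H](c2cc(OCc3ccccc3)cc(OCc3ccccc3)c2)C=1c1ccc(OCc2ccccc2)cc1
F3 | step 5 | (4R,5S)-6,8-bis(benzyloxy)-4-[4-(benzyloxy)phenyl]-5-[3,5-bis(benzyloxy)phenyl]-4,5-dihydro-1-benzoxepin-2(3H)-one | O1c2cc(OCc3ccccc3)cc(OCc3ccccc3)c2[C@H](c2cc(OCc3ccccc3)cc(OCc3ccccc3)c2)[C@@H](CC1=O)c1ccc(OCc2ccccc2)cc1
F0 | step 9 | none | none
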